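## Retrosynthetic overview

1. The target comes from its tris-silyl ether by one global desilylation.
2. Key disconnection: the pyran O1′–C2′ bond and the oxepine C10–ring C bond are cut together, leading back to an acyclic γ,δ-epoxy methyl ester of a 2-aryloxy-arylacetic acid. In the forward sense the ester carbonyl opens the epoxide and the resulting cation acylates ring C.
3. The epoxy ester comes from an arylacetate enolate and (2S,3R)-2,3-epoxyneryl triflate; Sharpless epoxidation of nerol is the only source of chirality.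
4. The arylacetate comes from methyl 2,4-dihydroxyphenylacetate by mono-silylation, bromination, Chan–Lam etherification (brings in ring C) and Negishi prenylation.
5. Ring order: rings A and C are bought as arenes; the pyran closes first and the oxepine second, in the same flask. Labels: ring A is the prenylated arene on C11, ring C the arene on C10 (C10 bears the pyran oxygen); pyran atoms are O1′, C2′ (quaternary), C3′ (carbinol), C4′ (CH2).

Assumption: the SMILES is read as (2′S,3′S), i.e. quaternary carbon S, carbinol carbon S, with the 3′-OH cis to the 4-methylpent-3-enyl chain.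

## Route

Step 1
Reactants: 1 nerol, (2Z)-3,7-dimethylocta-2,6-dien-1-ol
Product: 2 [(2S,3R)-3-methyl-3-(4-methylpent-3-en-1-yl)oxiran-2-yl]methanol ((2S,3R)-2,3-epoxynerol)
Conditions: Ti(OiPr)4 (10 mol %), L-(+)-diethyl tartrate (12 mol %), t-BuOOH (1.5 equiv), 4 Å MS, CH2Cl2, −20 °C
Reagents that add atoms: tert-butyl hydroperoxide, CC(C)(C)OO
Why: Katsuki–Sharpless asymmetric epoxidation: the titanium L-tartrate complex binds the allylic hydroxyl and delivers oxygen to one face of the Z-alkene, setting oxirane C2 (S) and C3 (R) together and leaving the remote trisubstituted alkene untouched.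

Step 2
Reactants: 2 (2S,3R)-2,3-epoxynerol
Product: 3 [(2S,3R)-3-methyl-3-(4-methylpent-3-en-1-yl)oxiran-2-yl]methyl trifluoromethanesulfonate
Conditions: Tf2O (1.1 equiv), 2,6-lutidine (1.3 equiv), CH2Cl2, −78 °C; cold pentane work-up, used at once
Reagents that add atoms: trifluoromethanesulfonic anhydride, O=S(=O)(OS(=O)(=O)C(F)(F)F)C(F)(F)F
Why: O-sulfonylation of the primary alcohol with a hindered base at −78 °C is fast and does not touch either oxirane stereocentre.

Step 3
Reactants: 4 methyl 2-(2,4-dihydroxyphenyl)acetate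
Product: 5 methyl 2-[4-(tert-butyldimethylsilyloxy)-2-hydroxyphenyl]acetate
Conditions: t-BuMe2SiCl (1.0 equiv), imidazole (1.2 equiv), CH2Cl2, −20 → 0 °C
Reagents that add atoms: tert-butyldimethylsilyl chloride, CC(C)(C)[Si](C)(C)Cl
Why: Sterically controlled silylation: the 4-OH is unhindered, whereas the 2-OH is flanked by the CH2CO2Me group and hydrogen-bonded to it, so one equivalent of silyl chloride reacts at O4.

Step 4
Reactants: 5 methyl 2-[4-(tert-butyldimethylsilyloxy)-2-hydroxyphenyl]acetate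
Product: 6 methyl 2-[5-bromo-4-(tert-butyldimethylsilyloxy)-2-hydroxyphenyl]acetate
Conditions: N-bromosuccinimide (1.0 equiv), CH2Cl2, −40 → 0 °C, dark
Reagents that add atoms: N-bromosuccinimide, O=C1CCC(=O)N1Br
Why: Electrophilic aromatic bromination: the free phenol directs para and the silyloxy group ortho, both to C5, which is also the less hindered of the two activated positions.

Step 5
Reactants: 6 methyl 2-[5-bromo-4-(tert-butyldimethylsilyloxy)-2-hydroxyphenyl]acetate; 7 [3-(tert-butyldimethylsilyloxy)phenyl]boronic acid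
Product: 8 methyl 2-{5-bromo-4-(tert-butyldimethylsilyloxy)-2-[3-(tert-butyldimethylsilyloxy)phenoxy]phenyl}acetate
Conditions: Cu(OAc)2 (20 mol %), pyridine (3 equiv), 4 Å MS, O2 (1 atm), CH2Cl2, rt; 7 (2 equiv)
Reagents that add atoms: none
Why: Chan–Lam oxidative copper-catalysed O-arylation of a phenol with an arylboronic acid runs at room temperature under near-neutral conditions, so the aryl bromide, both aryl silyl ethers and the ester survive.

Step 6
Reactants: 8 methyl 2-{5-bromo-4-(tert-butyldimethylsilyloxy)-2-[3-(tert-butyldimethylsilyloxy)phenoxy]phenyl}acetate; 9 1-bromo-3-methylbut-2-ene (prenyl bromide)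
Product: 11 methyl 2-{4-(tert-butyldimethylsilyloxy)-5-(3-methylbut-2-en-1-yl)-2-[3-(tert-butyldimethylsilyloxy)phenoxy]phenyl}acetate, via prenylzinc bromide 10 (not isolated)
Conditions: 9 (1.5 equiv), Zn, LiCl, THF, 0 °C; then 8, Pd(OAc)2 (2 mol %), CPhos (4 mol %), THF, rt
Reagents that add atoms: none
Why: Negishi cross-coupling: zinc insertion gives the allylic zinc reagent, and with a bulky biaryl dialkylphosphine reductive elimination occurs at the unsubstituted allyl terminus, giving the linear prenyl arene at room temperature without touching the ester or silyl ethers.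

Step 7
Reactants: 11 methyl 2-{4-(tert-butyldimethylsilyloxy)-5-(3-methylbut-2-en-1-yl)-2-[3-(tert-butyldimethylsilyloxy)phenoxy]phenyl}acetate; 3 (2S,3R)-2,3-epoxyneryl triflate
Product: 13 methyl 2-{4-(tert-butyldimethylsilyloxy)-5-(3-methylbut-2-en-1-yl)-2-[3-(tert-butyldimethylsilyloxy)phenoxy]phenyl}-3-[(2S,3R)-3-methyl-3-(4-methylpent-3-en-1-yl)oxiran-2-yl]propanoate (about 1:1 epimers at propanoate C2), via lithium ester enolate 12 (not isolated)
Conditions: LiN(iPr)2 (1.05 equiv), THF, −78 °C; then 3 (1.2 equiv), −78 → −40 °C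
Reagents that add atoms: none
Why: Enolate alkylation (SN2): the arylacetate enolate displaces the primary triflate at −78 °C far faster than it can open the trisubstituted epoxide, so both oxirane stereocentres are carried over unchanged (the new α-centre is destroyed in the next step).

Step 8
Reactants: 13 the epoxy ester from step 7
Product: 16 tris-silyl ether of the target: (2′S,3′S)-pyrano-fused dibenzo[b,f]oxepine carrying 3-OSi(t-Bu)Me2 and 2-prenyl on ring A plus 7-OSi(t-Bu)Me2 on ring C plus 3′-OSiMe3 on the pyran, via dialkoxycarbenium triflate 14 (not isolated), via cyclic methyl ketal 15 (not isolated)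
Conditions: Me3SiOTf (2.5 equiv), 2,6-di-tert-butyl-4-methylpyridine (3 equiv), CH2Cl2, −78 → 0 °C
Reagents that add atoms: trimethylsilyl trifluoromethanesulfonate, C[Si](C)(C)OS(=O)(=O)C(F)(F)F
Why: Proposed new method: Me3SiOTf silylates the epoxide oxygen and the ester carbonyl oxygen opens it 6-endo at the tertiary carbon with inversion (this sets the S quaternary centre C2′; the S carbinol centre C3′ is carried over from the epoxide) to give the 2-methoxy-oxanylium ion; a methyl ester cannot end the cascade by losing its alkyl group, so the cation is captured by ring C para to its silyloxy group in a seven-membered Friedel–Crafts closure to give the methyl ketal, from which Me3SiOTf and the hindered base expel methoxide as Me3SiOMe and remove the C11 proton to give the conjugated enol ether; the closest known reactions are Lewis-acid-promoted endo-selective epoxide openings terminated by ester or carbonate carbonyls, Friedel–Crafts acylation by orthoester-derived dialkoxycarbenium ions (Rieche/Gross type) and the silyl triflate/base conversion of ketals into enol ethers.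

Step 9
Reactants: 16 tris-silyl ether of the target
Product: 17 target CNP0185870.1: (2′S,3′S)-2′-methyl-2′-(4-methylpent-3-en-1-yl)-3′,4′-dihydro-2′H-pyrano ring fused across C10=C11 of 2-(3-methylbut-2-en-1-yl)dibenzo[b,f]oxepine-3,7-diol (O1′ on C10; C4′ on C11; 3′-OH)
Conditions: Bu4NF (4 equiv), AcOH (4 equiv), THF, 0 °C → rt
Reagents that add atoms: none
Why: Fluoride-mediated desilylation (Si–F bond formation) cleaves both aryl silyl ethers and the trimethylsilyl ether under acetic-acid-buffered conditions that leave the enol ether, the alkenes and both stereocentres untouched.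

## Compound list

1 | nerol, (2Z)-3,7-dimethylocta-2,6-dien-1-ol | CC(C)=CCC/C(C)=C\CO | starting material
2 | [(2S,3R)-3-methyl-3-(4-methylpent-3-en-1-yl)oxiran-2-yl]methanol | OC[C@@H]1O[C@]1(C)CCC=C(C)C | intermediate
3 | [(2S,3R)-3-methyl-3-(4-methylpent-3-en-1-yl)oxiran-2-yl]methyl trifluoromethanesulfonate | FC(F)(F)S(=O)(=O)OC[C@@H]1O[C@]1(C)CCC=C(C)C | intermediate
4 | methyl 2-(2,4-dihydroxyphenyl)acetate | COC(=O)Cc1ccc(O)cc1O | starting material
5 | methyl 2-[4-(tert-butyldimethylsilyloxy)-2-hydroxyphenyl]acetate | COC(=O)Cc1ccc(O[Si](C)(C)C(C)(C)C)cc1O | intermediate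
6 | methyl 2-[5-bromo-4-(tert-butyldimethylsilyloxy)-2-hydroxyphenyl]acetate | COC(=O)Cc1cc(Br)c(O[Si](C)(C)C(C)(C)C)cc1O | intermediate
7 | [3-(tert-butyldimethylsilyloxy)phenyl]boronic acid | OB(O)c1cccc(O[Si](C)(C)C(C)(C)C)c1 | starting material
8 | methyl 2-{5-bromo-4-(tert-butyldimethylsilyloxy)-2-[3-(tert-butyldimethylsilyloxy)phenoxy]phenyl}acetate | COC(=O)Cc1cc(Br)c(O[Si](C)(C)C(C)(C)C)cc1Oc1cccc(O[Si](C)(C)C(C)(C)C)c1 | intermediate
9 | 1-bromo-3-methylbut-2-ene | CC(C)=CCBr | starting material
10 | (3-methylbut-2-en-1-yl)zinc bromide | CC(C)=CC[Zn]Br | intermediate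
11 | methyl 2-{4-(tert-butyldimethylsilyloxy)-5-(3-methylbut-2-en-1-yl)-2-[3-(tert-butyldimethylsilyloxy)phenoxy]phenyl}acetate | COC(=O)Cc1cc(CC=C(C)C)c(O[Si](C)(C)C(C)(C)C)cc1Oc1cccc(O[Si](C)(C)C(C)(C)C)c1 | intermediate
12 | lithium enolate of the methyl arylacetate | [Li+].COC([O-])=Cc1cc(CC=C(C)C)c(O[Si](C)(C)C(C)(C)C)cc1Oc1cccc(O[Si](C)(C)C(C)(C)C)c1 | intermediate
13 | methyl 2-aryl-3-[(2S,3R)-3-methyl-3-(4-methylpent-3-en-1-yl)oxiran-2-yl]propanoate (aryl as in the arylacetate; epimers at C2) | COC(=O)C(C[C@@H]1O[C@]1(C)CCC=C(C)C)c1cc(CC=C(C)C)c(O[Si](C)(C)C(C)(C)C)cc1Oc1cccc(O[Si](C)(C)C(C)(C)C)c1 | intermediate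
14 | 3-aryl-2-methoxy-6-methyl-6-(4-methylpent-3-en-1-yl)-5-(trimethylsilyloxy)oxan-2-ylium triflate (quaternary carbon inverted) | CC(C)=CCC[C@]1(C)[O+]=C(OC)C(C[C@@H]1O[Si](C)(C)C)c1cc(CC=C(C)C)c(O[Si](C)(C)C(C)(C)C)cc1Oc1cccc(O[Si](C)(C)C(C)(C)C)c1.[O-]S(=O)(=O)C(F)(F)F | intermediate
15 | pyrano-fused 10-methoxy-10,11-dihydrodibenzo[b,f]oxepine ketal (C10 bears OMe and O1′; C11–H) | CC(C)=CCC[C@]1(C)OC2(OC)C(C[C@@H]1O[Si](C)(C)C)c1cc(CC=C(C)C)c(O[Si](C)(C)C(C)(C)C)cc1Oc1cc(O[Si](C)(C)C(C)(C)C)ccc12 | intermediate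
16 | tris-silyl ether of the target (3- and 7-O-tert-butyldimethylsilyl; 3′-O-trimethylsilyl; 2′S,3′S) | CC(C)=CCC[C@]1(C)OC2=C(C[C@@H]1O[Si](C)(C)C)c1cc(CC=C(C)C)c(O[Si](C)(C)C(C)(C)C)cc1Oc1cc(O[Si](C)(C)C(C)(C)C)ccc12 | intermediate
17 | CNP0185870.1 (2′S,3′S) | CC(C)=CCC[C@]1(C)OC2=C(C[C@@H]1O)c1cc(CC=C(C)C)c(O)cc1Oc1cc(O)ccc12 | target

## Step count and risks

Total steps: 9. Longest linear sequence: 7 (steps 3 to 9, from compound 4); steps 1 and 2 form the second branch.

Most likely to fail:

**Step 8 (double ring closure).** This is an untested cascade. The epoxide may open 5-exo or rearrange to a ketone. The oxanylium ion may also stall as a ketene acetal or lactone instead of acylating ring C. The fallback sets out from 11 and comes back at 16, building the oxepine first as a ketone and closing the pyran afterwards. Me3SnOH in 1,2-dichloroethane at 80 °C hydrolyses the methyl ester without cleaving the aryl silyl ethers and gives 2-{4-(tert-butyldimethylsilyloxy)-5-(3-methylbut-2-en-1-yl)-2-[3-(tert-butyldimethylsilyloxy)phenoxy]phenyl}acetic acid F1. 1-Chloro-N,N,2-trimethylprop-1-en-1-amine in CH2Cl2 converts it under neutral conditions into the arylacetyl chloride F2. SnCl4 with 2,6-di-tert-butyl-4-methylpyridine in CH2Cl2 at −78 °C closes the seven-membered ring by Friedel–Crafts acylation para to the ring C silyloxy group, giving 3,7-bis(tert-butyldimethylsilyloxy)-2-(3-methylbut-2-en-1-yl)dibenzo[b,f]oxepin-10(11H)-one F3. LiN(SiMe3)2 in THF at −78 °C followed by triflate 3 alkylates C11 and gives the 11-(epoxyalkyl) ketone F4. Me3SiOTf with the same pyridine base then makes the ketone oxygen open the epoxide 6-endo with inversion, and loss of the C11 proton gives 16.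

**Step 7 (enolate alkylation with a labile epoxy triflate).** The triflate may decompose, or the product enolate may attack its own epoxide. The fallback sets out from 11 (and 2) and comes back at 13, using a soft malonate nucleophile and a stable iodide. LiN(SiMe3)2 (2.1 equiv) and allyl chloroformate in THF at −78 °C convert 11 into the allyl methyl arylmalonate F5. PPh3, I2 and imidazole in CH2Cl2 at 0 °C convert 2 into (2R,3R)-2-(iodomethyl)-3-methyl-3-(4-methylpent-3-en-1-yl)oxirane F6 (same geometry, descriptor changes with the iodine). NaH in THF/DMF at 0 → 40 °C joins them to the quaternary allyl methyl malonate F7. Pd(PPh3)4 (5 mol %, zerovalent palladium) with HCO2H and Et3N in THF at 40 °C removes the allyl ester and the resulting acid decarboxylates, which gives 13.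

**Step 6 (prenylation).** The coupling may give the branched (1,1-dimethylallyl) isomer, or the zinc reagent may attack the ester. The fallback sets out from 8 and comes back at 11. Stille coupling with Bu3SnCH2CH=CH2 and Pd(PPh3)4 in DMF at 90 °C gives the allyl arene methyl 2-{5-allyl-4-(tert-butyldimethylsilyloxy)-2-[3-(tert-butyldimethylsilyloxy)phenoxy]phenyl}acetate F8, which has no regiochemical ambiguity. Cross-metathesis with excess 2-methylbut-2-ene and the second-generation Grubbs catalyst RuCl2(=CHPh)(PCy3)(H2IMes) in CH2Cl2 at 40 °C turns the allyl group into prenyl, which gives 11.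

## Further compounds

F1 | step 8 | 2-{4-(tert-butyldimethylsilyloxy)-5-(3-methylbut-2-en-1-yl)-2-[3-(tert-butyldimethylsilyloxy)phenoxy]phenyl}acetic acid | OC(=O)Cc1cc(CC=C(C)C)c(O[Si](C)(C)C(C)(C)C)cc1Oc1cccc(O[Si](C)(C)C(C)(C)C)c1
F2 | step 8 | 2-{4-(tert-butyldimethylsilyloxy)-5-(3-methylbut-2-en-1-yl)-2-[3-(tert-butyldimethylsilyloxy)phenoxy]phenyl}acetyl chloride | ClC(=O)Cc1cc(CC=C(C)C)c(O[Si](C)(C)C(C)(C)C)cc1Oc1cccc(O[Si](C)(C)C(C)(C)C)c1
F3 | step 8 | 3,7-bis(tert-butyldimethylsilyloxy)-2-(3-methylbut-2-en-1-yl)dibenzo[b,f]oxepin-10(11H)-one | O=C1Cc2cc(CC=C(C)C)c(O[Si](C)(C)C(C)(C)C)cc2Oc2cc(O[Si](C)(C)C(C)(C)C)ccc12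
F4 | step 8 | 3,7-bis(tert-butyldimethylsilyloxy)-2-(3-methylbut-2-en-1-yl)-11-{[(2S,3R)-3-methyl-3-(4-methylpent-3-en-1-yl)oxiran-2-yl]methyl}dibenzo[b,f]oxepin-10(11H)-one | O=C1C(C[C@@H]3O[C@]3(C)CCC=C(C)C)c2cc(CC=C(C)C)c(O[Si](C)(C)C(C)(C)C)cc2Oc2cc(O[Si](C)(C)C(C)(C)C)ccc12
F5 | step 7 | allyl methyl 2-{4-(tert-butyldimethylsilyloxy)-5-(3-methylbut-2-en-1-yl)-2-[3-(tert-butyldimethylsilyloxy)phenoxy]phenyl}malonate | COC(=O)C(C(=O)OCC=C)c1cc(CC=C(C)C)c(O[Si](C)(C)C(C)(C)C)cc1Oc1cccc(O[Si](C)(C)C(C)(C)C)c1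
F6 | step 7 | (2R,3R)-2-(iodomethyl)-3-methyl-3-(4-methylpent-3-en-1-yl)oxirane | IC[C@@H]1O[C@]1(C)CCC=C(C)C
F7 | step 7 | allyl methyl 2-aryl-2-{[(2S,3R)-3-methyl-3-(4-methylpent-3-en-1-yl)oxiran-2-yl]methyl}malonate | COC(=O)C(C[C@@H]1O[C@]1(C)CCC=C(C)C)(C(=O)OCC=C)c1cc(CC=C(C)C)c(O[Si](C)(C)C(C)(C)C)cc1Oc1cccc(O[Si](C)(C)C(C)(C)C)c1
F8 | step 6 | methyl 2-{5-allyl-4-(tert-butyldimethylsilyloxy)-2-[3-(tert-butyldimethylsilyloxy)phenoxy]phenyl}acetate | COC(=O)Cc1cc(CC=C)c(O[Si](C)(C)C(C)(C)C)cc1Oc1cccc(O[Si](C)(C)C(C)(C)C)c1
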